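**Retrosynthetic overview**
- The target is fisetinidol-(4β→6)-fisetinidol-(4α→6)-leucofisetinidin. Both interflavan bonds are cut. C4(top)–C6(middle), 3,4-cis, comes from aryllithium addition to a chroman-4-one followed by semipinacol shift and reduction. C4(middle)–C6(bottom), 3,4-trans, comes from a Friedel–Crafts alkylation.
- All three flavan units derive from one monomer, tri-O-benzyl-(2R,3R)-fustin 7. Its ring C is not closed as a six-membered ring. It is grown from the five-membered hemiacetal ring of 2 by inserting the aryl-bearing carbon C2 from a chiral sulfonium ylide.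
- Enabling feature, in ring C: O1 and the C3 oxygen sit anti on the neighbouring carbons C2 (benzylic to ring B) and C3, and O1 reaches C3 by the short path C8a–C4a–C4. O1 can therefore first rest on C3 in a five-membered ring (O1, C3, C4, C4a, C8a) and move to C2 when C2 arrives.
- Ring order: rings A and B are bought. The five-membered O-heterocycle forms in step 1 and becomes ring C in step 3. One batch of 7 supplies ring C of all three units, and no ring is formed afterwards.

Key step: step 3

Remark 1: the α face of ring C is the face that carries ring B at C2; the β face is the opposite one. Bn = benzyl, TBS = tert-butyldimethylsilyl.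
Remark 2 (assumption): the 2-hydroxyaryl glyoxal from step 1 is taken to rest as its ring tautomer, the five-membered hemiacetal 2.
Remark 3 (assumption): the (1S,4S,5S) sulfide 4 is taken to deliver the (αR,βS) epoxy ketone. If the sense of induction is opposite, its enantiomer is used and nothing else changes.

**Step 1**
Reactants: 1 1-[4-(benzyloxy)-2-hydroxyphenyl]ethan-1-one
Product: 2 6-(benzyloxy)-2-hydroxy-1-benzofuran-3(2H)-one (cyclic hemiacetal, both epimers at the hemiacetal carbon)
Conditions: SeO2, 1,4-dioxane–H2O, 90 °C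
Reagents that add atoms: selenium dioxide, O=[Se]=O
Why: The Riley oxidation of the methyl ketone stops at the glyoxal, and the ortho phenol adds to the new aldehyde so that the product should rest as the five-membered hemiacetal, whose only stereocentre epimerises freely.

**Step 2**
Reactants: 3 [3,4-bis(benzyloxy)phenyl]methanol; 4 (1S,4S,5S)-4,7,7-trimethyl-6-thiabicyclo[3.2.1]octane (isothiocineole)
Product: 5 (1S,4S,5S)-6-[3,4-bis(benzyloxy)benzyl]-4,7,7-trimethyl-6-thiabicyclo[3.2.1]octan-6-ium tetrafluoroborate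
Conditions: HBF4·OEt2, CH2Cl2, 0 °C → rt
Reagents that add atoms: tetrafluoroboric acid (as diethyl etherate), [H+].F[B-](F)(F)F
Why: In this SN1-type S-alkylation the acid ionises the electron-rich benzylic alcohol and the sulfide captures the cation on its exposed exo lone pair, which should give one sulfonium diastereomer with a non-nucleophilic counter-ion.

**Step 3**
Reactants: 2 6-(benzyloxy)-2-hydroxy-1-benzofuran-3(2H)-one; 5 sulfonium tetrafluoroborate
Product: 7 (2R,3R)-7-(benzyloxy)-2-[3,4-bis(benzyloxy)phenyl]-3-hydroxychroman-4-one (tri-O-benzylfustin; 2,3-trans), via epoxy ketone phenoxide 6 (not isolated)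
Conditions: KN(SiMe3)2 (2 equiv), THF, −78 → 0 °C; then AcOH
Reagents that add atoms: none
Why: Proposed new method: base opens the five-membered hemiacetal 2 to its glyoxal phenoxide and converts 5 into the benzylic sulfonium ylide, which adds to the aldehyde carbon; collapse of the anti betaine expels sulfide 4 and gives the trans epoxy ketone 6, whose phenoxide opens the benzylic epoxide carbon, so the ArCH unit is inserted between O1 and the former hemiacetal carbon and the ring (O1, C3, C4, C4a, C8a) grows from five to six members. The closest known reaction types are the Johnson–Corey–Chaykovsky epoxidation with chiral sulfonium benzylides, its use on ring-chain tautomeric lactols and hemiaminals with closure in the same flask, and the phenoxide opening of 2'-hydroxychalcone epoxides in the Algar–Flynn–Oyamada reaction. Ring C closes in the 6-endo-tet mode with inversion at C2. C3 is set by the aldehyde face that the sulfide-bound ylide attacks (reagent control by 4), and C2 follows from the trans epoxide geometry plus the invertive opening, which together can only give the 2,3-trans product. The step needs aldehyde-over-ketone selectivity, secured because the aryl ketone is deactivated by the ortho phenoxide and the para benzyloxy group and the glyoxal has no enolisable hydrogen. It also needs 6-endo over 5-exo opening, secured by the 3,4-dialkoxyphenyl group, which takes up positive charge at C2.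

**Step 4**
Reactants: 7 tri-O-benzylfustin
Product: 8 (2R,3R)-7-(benzyloxy)-2-[3,4-bis(benzyloxy)phenyl]-3-[(tert-butyldimethylsilyl)oxy]chroman-4-one
Conditions: t-BuMe2SiOSO2CF3, 2,6-lutidine, CH2Cl2, −40 → 0 °C
Reagents that add atoms: tert-butyldimethylsilyl trifluoromethanesulfonate, CC(C)(C)[Si](C)(C)OS(=O)(=O)C(F)(F)F
Why: This is a standard silylation of a hindered secondary alcohol under non-basic conditions, which avoids base-induced opening of ring C and leaves C2 and C3 untouched.

**Step 5**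
Reactants: 8 3-O-TBS ketone
Product: 9 (2R,3S,4R)-7-(benzyloxy)-2-[3,4-bis(benzyloxy)phenyl]-3-[(tert-butyldimethylsilyl)oxy]chroman-4-ol (2,3-trans-3,4-trans)
Conditions: NaBH4, CeCl3·7H2O, MeOH–THF, −40 °C
Reagents that add atoms: none
Why: In this Luche reduction the small hydride attacks the chromanone carbonyl along the axial trajectory on the β face and should give the equatorial 4α-alcohol, which is the 3,4-trans relationship of the bottom unit.

**Step 6**
Reactants: 9 3-O-TBS-4-ol
Product: 10 3,4-bis-O-TBS ether of 9 (bottom-unit nucleophile, C6–H free)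
Conditions: t-BuMe2SiOSO2CF3, 2,6-lutidine, CH2Cl2, −78 → −20 °C
Reagents that add atoms: tert-butyldimethylsilyl trifluoromethanesulfonate, CC(C)(C)[Si](C)(C)OS(=O)(=O)C(F)(F)F
Why: Buffered silylation masks the ionisable C4 oxygen of the future bottom unit as an ether that survives organolithium reagents and traces of acid, with no change at any stereocentre.

**Step 7**
Reactants: 9 3-O-TBS-4-ol
Product: 11 (2R,3S,4R)-7-(benzyloxy)-2-[3,4-bis(benzyloxy)phenyl]-6-bromo-3-[(tert-butyldimethylsilyl)oxy]chroman-4-ol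
Conditions: N-bromosuccinimide, CH2Cl2, −78 → 0 °C
Reagents that add atoms: N-bromosuccinimide, O=C1CCC(=O)N1Br
Why: Electrophilic aromatic bromination should go to C6 of ring A, which is ortho to the benzyloxy group, para to O1 and less crowded than C8, and the bromine both blocks self-condensation of this unit and serves as the later lithiation handle.

**Step 8**
Reactants: 11 6-bromo-4-ol
Product: 12 4-O-(2,2,2-trichloroacetimidoyl) derivative of 11 (middle-unit electrophile)
Conditions: Cl3CCN, 1,8-diazabicyclo[5.4.0]undec-7-ene (cat.), CH2Cl2, 0 °C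
Reagents that add atoms: trichloroacetonitrile, N#CC(Cl)(Cl)Cl
Why: Base-catalysed addition of the alcohol to trichloroacetonitrile turns the C4 hydroxyl into an imidate, a leaving group that ionises under far milder acid than the silyl ether at C4 of 10.

**Step 9**
Reactants: 10 bottom-unit nucleophile; 12 middle-unit imidate
Product: 13 bromo dimer: 7,3',4'-tri-O-benzyl-6-bromo-3-O-TBS-fisetinidol-(4α→6)-7,3',4'-tri-O-benzyl-3,4-di-O-TBS-leucofisetinidin
Conditions: Me3SiOSO2CF3 (cat.), 4 Å molecular sieves, CH2Cl2, −78 °C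
Reagents that add atoms: none
Why: In this Friedel–Crafts alkylation with a benzylic trichloroacetimidate, the C4 cation (stabilised by O1 and the 7-benzyloxy group) is attacked by C6 of 10 on the α face, opposite the bulky 3β-silyloxy group, which sets the 3,4-trans (4α) interflavan bond.

**Step 10**
Reactants: 13 bromo dimer; 8 3-O-TBS ketone
Product: 15 trimer carbinol (top unit: tertiary 4β-OH and 4α-aryl; 3β-OTBS), via aryllithium 14 (not isolated)
Conditions: t-BuLi (2 equiv), THF, −78 °C; then 8, −78 → −40 °C; then H2O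
Reagents that add atoms: none
Why: Bromine–lithium exchange followed by 1,2-addition of the aryllithium to the chroman-4-one carbonyl forms the C4(top)–C6(middle) bond with the aryl group entering opposite the 3-silyloxy group, and the configuration of this carbinol centre is erased in the next step.

**Step 11**
Reactants: 15 trimer carbinol
Product: 17 protected trimer with free 3β-OH in the top unit (top unit 2,3-trans-3,4-cis; 4β-aryl), via flavan-3-one 16 (not isolated)
Conditions: camphor-10-sulfonic acid (cat.), moist CH2Cl2, −20 → 0 °C; then Et3N, MeOH, NaBH4, −78 °C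
Reagents that add atoms: none
Why: This is a semipinacol rearrangement (1,2-hydride shift with loss of the silyl group) followed by borohydride reduction: the doubly benzylic tertiary alcohol ionises, the axial H-3 shifts suprafacially on the α face to C4 (a centre that, while still epimerisable in 16, also prefers the quasi-axial 4β-aryl position that avoids peri strain with H-5), and hydride then attacks the C3 carbonyl from the open α face, anti to the axial aryl group, to give the equatorial 3β-alcohol.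

**Step 12**
Reactants: 17 protected trimer
Product: 18 nona-O-benzyl trimer with the four aliphatic hydroxyl groups free
Conditions: Bu4NF, AcOH, THF, 0 °C → rt
Reagents that add atoms: none
Why: Buffered fluoride cleaves the three silyl ethers without acid or strong base, so the benzylic C4 alcohol of the bottom unit should neither ionise nor epimerise.

**Step 13**
Reactants: 18 nona-O-benzyl trimer
Product: 19 fisetinidol-(4β→6)-fisetinidol-(4α→6)-(2R,3S,4R)-leucofisetinidin (target)
Conditions: H2 (1 atm), Pd(OH)2/C, THF–MeOH, rt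
Reagents that add atoms: none
Why: Hydrogenolysis of the nine aryl benzyl ethers in neutral medium is much faster than cleavage of the secondary benzylic alcohol or of the benzylic C2–O1 bonds, so all nine stereocentres should be kept.

**Compound list**
1 | 1-[4-(benzyloxy)-2-hydroxyphenyl]ethan-1-one | CC(=O)c1ccc(OCc2ccccc2)cc1O | starting material
2 | 6-(benzyloxy)-2-hydroxy-1-benzofuran-3(2H)-one (hemiacetal, epimeric at C2) | OC1Oc2cc(OCc3ccccc3)ccc2C1=O | intermediate
3 | [3,4-bis(benzyloxy)phenyl]methanol | OCc1ccc(OCc2ccccc2)c(OCc2ccccc2)c1 | starting material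
4 | (1S,4S,5S)-4,7,7-trimethyl-6-thiabicyclo[3.2.1]octane (isothiocineole) | C[C@H]1CC[C@H]2C[C@@H]1SC2(C)C | starting material
5 | 6-[3,4-bis(benzyloxy)benzyl] sulfonium tetrafluoroborate of 4 (benzyl group on the exo lone pair) | C[C@H]1CC[C@H]2C[C@@H]1[S@+](Cc3ccc(OCc4ccccc4)c(OCc4ccccc4)c3)C2(C)C.F[B-](F)(F)F | intermediate
6 | potassium 5-(benzyloxy)-2-{[(2R,3S)-3-[3,4-bis(benzyloxy)phenyl]oxiran-2-yl]carbonyl}phenolate (trans epoxide) | [K+].[O-]c1cc(OCc2ccccc2)ccc1C(=O)[C@@H]1O[C@H]1c1ccc(OCc2ccccc2)c(OCc2ccccc2)c1 | intermediate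
7 | (2R,3R)-7-(benzyloxy)-2-[3,4-bis(benzyloxy)phenyl]-3-hydroxychroman-4-one | O(Cc3ccccc3)c1ccc2c(c1)O[C@H](c1ccc(OCc3ccccc3)c(OCc3ccccc3)c1)[C@@H](O)C2=O | intermediate
8 | 3-O-TBS ether of 7 | O(Cc3ccccc3)c1ccc2c(c1)O[C@H](c1ccc(OCc3ccccc3)c(OCc3ccccc3)c1)[C@@H](O[Si](C)(C)C(C)(C)C)C2=O | intermediate
9 | (2R,3S,4R)-3-O-TBS-chroman-4-ol (3,4-trans) | O(Cc3ccccc3)c1ccc2c(c1)O[C@H](c1ccc(OCc3ccccc3)c(OCc3ccccc3)c1)[C@@H](O[Si](C)(C)C(C)(C)C)[C@@H]2O | intermediate
10 | 3,4-bis-O-TBS ether of 9 | O(Cc3ccccc3)c1ccc2c(c1)O[C@H](c1ccc(OCc3ccccc3)c(OCc3ccccc3)c1)[C@@H](O[Si](C)(C)C(C)(C)C)[C@@H]2O[Si](C)(C)C(C)(C)C | intermediate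
11 | 6-bromo derivative of 9 | O(Cc3ccccc3)c1c(Br)cc2c(c1)O[C@H](c1ccc(OCc3ccccc3)c(OCc3ccccc3)c1)[C@@H](O[Si](C)(C)C(C)(C)C)[C@@H]2O | intermediate
12 | 4-O-trichloroacetimidate of 11 | O(Cc3ccccc3)c1c(Br)cc2c(c1)O[C@H](c1ccc(OCc3ccccc3)c(OCc3ccccc3)c1)[C@@H](O[Si](C)(C)C(C)(C)C)[C@@H]2OC(=N)C(Cl)(Cl)Cl | intermediate
13 | bromo dimer, (4α→6) linked, middle unit 6-Br and 3-OTBS, bottom unit 3,4-di-OTBS | Brc1cc2c(cc1OCc3ccccc3)O[C@H](c1ccc(OCc3ccccc3)c(OCc3ccccc3)c1)[C@@H](O[Si](C)(C)C(C)(C)C)[C@@H]2c1cc2c(cc1OCc3ccccc3)O[C@H](c1ccc(OCc3ccccc3)c(OCc3ccccc3)c1)[C@@H](O[Si](C)(C)C(C)(C)C)[C@@H]2O[Si](C)(C)C(C)(C)C | intermediate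
14 | 6-lithio dimer from 13 | [Li]c1cc2c(cc1OCc3ccccc3)O[C@H](c1ccc(OCc3ccccc3)c(OCc3ccccc3)c1)[C@@H](O[Si](C)(C)C(C)(C)C)[C@@H]2c1cc2c(cc1OCc3ccccc3)O[C@H](c1ccc(OCc3ccccc3)c(OCc3ccccc3)c1)[C@@H](O[Si](C)(C)C(C)(C)C)[C@@H]2O[Si](C)(C)C(C)(C)C | intermediate
15 | trimer carbinol (top unit 3β-OTBS, 4β-OH, 4α-aryl) | O(Cc3ccccc3)c1ccc2c(c1)O[C@H](c1ccc(OCc3ccccc3)c(OCc3ccccc3)c1)[C@@H](O[Si](C)(C)C(C)(C)C)[C@]2(O)c1cc2c(cc1OCc3ccccc3)O[C@H](c1ccc(OCc3ccccc3)c(OCc3ccccc3)c1)[C@@H](O[Si](C)(C)C(C)(C)C)[C@@H]2c1cc2c(cc1OCc3ccccc3)O[C@H](c1ccc(OCc3ccccc3)c(OCc3ccccc3)c1)[C@@H](O[Si](C)(C)C(C)(C)C)[C@@H]2O[Si](C)(C)C(C)(C)C | intermediate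
16 | trimer with a 2,4-trans-4β-arylflavan-3-one top unit | O(Cc3ccccc3)c1ccc2c(c1)O[C@H](c1ccc(OCc3ccccc3)c(OCc3ccccc3)c1)C(=O)[C@H]2c1cc2c(cc1OCc3ccccc3)O[C@H](c1ccc(OCc3ccccc3)c(OCc3ccccc3)c1)[C@@H](O[Si](C)(C)C(C)(C)C)[C@@H]2c1cc2c(cc1OCc3ccccc3)O[C@H](c1ccc(OCc3ccccc3)c(OCc3ccccc3)c1)[C@@H](O[Si](C)(C)C(C)(C)C)[C@@H]2O[Si](C)(C)C(C)(C)C | intermediate
17 | nona-O-benzyl tris-O-TBS trimer, top 3β-OH free | O(Cc3ccccc3)c1ccc2c(c1)O[C@H](c1ccc(OCc3ccccc3)c(OCc3ccccc3)c1)[C@@H](O)[C@H]2c1cc2c(cc1OCc3ccccc3)O[C@H](c1ccc(OCc3ccccc3)c(OCc3ccccc3)c1)[C@@H](O[Si](C)(C)C(C)(C)C)[C@@H]2c1cc2c(cc1OCc3ccccc3)O[C@H](c1ccc(OCc3ccccc3)c(OCc3ccccc3)c1)[C@@H](O[Si](C)(C)C(C)(C)C)[C@@H]2O[Si](C)(C)C(C)(C)C | intermediate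
18 | nona-O-benzyl trimer, four aliphatic OH free | O(Cc3ccccc3)c1ccc2c(c1)O[C@H](c1ccc(OCc3ccccc3)c(OCc3ccccc3)c1)[C@@H](O)[C@H]2c1cc2c(cc1OCc3ccccc3)O[C@H](c1ccc(OCc3ccccc3)c(OCc3ccccc3)c1)[C@@H](O)[C@@H]2c1cc2c(cc1OCc3ccccc3)O[C@H](c1ccc(OCc3ccccc3)c(OCc3ccccc3)c1)[C@@H](O)[C@@H]2O | intermediate
19 | fisetinidol-(4β→6)-fisetinidol-(4α→6)-(2R,3S,4R)-leucofisetinidin | Oc1ccc2c(c1)O[C@H](c1ccc(O)c(O)c1)[C@@H](O)[C@H]2c1cc2c(cc1O)O[C@H](c1ccc(O)c(O)c1)[C@@H](O)[C@@H]2c1cc2c(cc1O)O[C@H](c1ccc(O)c(O)c1)[C@@H](O)[C@@H]2O | target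

**Total step count:** 13.
**Longest linear sequence:** 11 steps (1, 3, 4, 5, 7, 8, 9, 10, 11, 12, 13).

**Steps most likely to fail**

1. **Step 3.**
- Risk: the ylide may be quenched by proton transfer. The glyoxal phenoxide may decay by an intramolecular hydride shift before it is intercepted. The phenoxide may open the epoxide in the 5-exo sense and then lose water.
- Fallback (known chemistry, from 1 back to 7): the phenol of 1 is protected with chloromethyl methyl ether and i-Pr2NEt as 1-[4-(benzyloxy)-2-(methoxymethoxy)phenyl]ethan-1-one F1. A Claisen–Schmidt condensation with commercial 3,4-bis(benzyloxy)benzaldehyde (KOH, EtOH) gives the (E)-chalcone F2. A Juliá–Colonna epoxidation (poly-L-leucine, H2O2, NaOH, toluene–water) gives the (αR,βS)-epoxychalcone F3. Acid-catalysed methanolysis of the acetal frees the phenol, which opens the epoxide at the benzylic carbon to give 7.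

2. **Step 11.**
- Risk: the cation may lose a proton and be re-protonated without facial bias, which leaves C4 under incomplete control. C2 may epimerise at the ketone stage. The acid may ionise the benzylic silyl ether of the bottom unit.
- Fallback (from 15 back to 18): the tertiary hydroxyl is removed directly by ionic hydrogenation (Bu3SnH, CF3CO2H, CH2Cl2, −40 °C). Hydride is captured by the C4 cation on the face opposite the 3β-silyloxy group. This keeps C3 as made in step 3 and gives the nona-O-benzyl tetrakis-O-TBS trimer F4, whose four silyl ethers are then cleaved with Bu4NF/AcOH to reach 18.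

3. **Step 13.**
- Risk: over-reduction, meaning hydrogenolytic loss of the free benzylic hydroxyl at C4 of the bottom unit. Acid traces on the catalyst could also start ionisation and self-condensation.
- Fallback (from 17 back to 19): the order of deprotection is reversed. Hydrogenolysis is run on 17 with the three silyl ethers still in place, so the C4–O bond of the bottom unit is shielded, and this gives the nonaphenol tris-O-TBS trimer F5. The silyl groups are then removed with Et3N·3HF in THF to give 19.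

**Further compounds**
F1 | step 3 | 1-[4-(benzyloxy)-2-(methoxymethoxy)phenyl]ethan-1-one | CC(=O)c1ccc(OCc2ccccc2)cc1OCOC
F2 | step 3 | (E)-1-[4-(benzyloxy)-2-(methoxymethoxy)phenyl]-3-[3,4-bis(benzyloxy)phenyl]prop-2-en-1-one | COCOc1cc(OCc2ccccc2)ccc1C(=O)/C=C/c1ccc(OCc2ccccc2)c(OCc2ccccc2)c1
F3 | step 3 | [4-(benzyloxy)-2-(methoxymethoxy)phenyl]{(2R,3S)-3-[3,4-bis(benzyloxy)phenyl]oxiran-2-yl}methanone | COCOc1cc(OCc2ccccc2)ccc1C(=O)[C@@H]1O[C@H]1c1ccc(OCc2ccccc2)c(OCc2ccccc2)c1
F4 | step 11 | nona-O-benzyl tetrakis-O-TBS trimer (top unit 3β-OTBS, 4β-aryl) | O(Cc3ccccc3)c1ccc2c(c1)O[C@H](c1ccc(OCc3ccccc3)c(OCc3ccccc3)c1)[C@@H](O[Si](C)(C)C(C)(C)C)[C@H]2c1cc2c(cc1OCc3ccccc3)O[C@H](c1ccc(OCc3ccccc3)c(OCc3ccccc3)c1)[C@@H](O[Si](C)(C)C(C)(C)C)[C@@H]2c1cc2c(cc1OCc3ccccc3)O[C@H](c1ccc(OCc3ccccc3)c(OCc3ccccc3)c1)[C@@H](O[Si](C)(C)C(C)(C)C)[C@@H]2O[Si](C)(C)C(C)(C)C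
F5 | step 13 | nonaphenol tris-O-TBS trimer | Oc1ccc2c(c1)O[C@H](c1ccc(O)c(O)c1)[C@@H](O)[C@H]2c1cc2c(cc1O)O[C@H](c1ccc(O)c(O)c1)[C@@H](O[Si](C)(C)C(C)(C)C)[C@@H]2c1cc2c(cc1O)O[C@H](c1ccc(O)c(O)c1)[C@@H](O[Si](C)(C)C(C)(C)C)[C@@H]2O[Si](C)(C)C(C)(C)C
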